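**Retrosynthetic overview**
1. The plan rests on one feature of ring C (the chlorinated hydroxycyclopentenone): the exocyclic trisubstituted C11=C1' alkene with the C5' stereocentre directly beside it. Cutting C1'–C5' turns the alkene into a C11≡C1' alkyne and C5' into an aldehyde, with C2'–C3'–C4' as the link.
2. Target ⇒ C5' chloride (hydrolysis of two dioxolanes and one silyl ether, then enolisation) ⇒ C5' allylic alcohol (SN2 with inversion) ⇒ bis-dioxolane alkynal (rhodium/H2 reductive carbocyclisation).
3. Alkynal ⇒ ynone ⇒ decalin acetylide plus a four-carbon Weinreb amide (C2'–C5') made from ethyl 4-chloroacetoacetate.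
4. Decalin alkyne ⇒ 8β-hydroxy-11-aldehyde ⇒ 8-epi-sclareolide ⇒ (+)-sclareolide. C12 is cut off and C1' is added.
5. Ring order: rings A and B come ready-made with sclareolide, and ring C is closed in the third-last step.

Key step: step 14

Numbering: drimane numbering is used for rings A and B (C4 gem-dimethyl, C5/C10 ring fusion, C8 carbinol, C9, C11 the exocyclic CH, C12 the lactone carbonyl of sclareolide). Ring C is C1' (ylidene carbon), C2' (enol carbon), C3' (CH), C4' (ketone) and C5' (CHCl).
Assumption: the sense of induction of the biaryl bisphosphine at this aldehyde cannot be read from the substrate. The ligand is defined as the enantiomer that gives the (5'S) alcohol.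
Assumption: the two enol forms of the 1,3-dione interconvert by proton transfer, and the drawn C2' enol/C4' ketone form is taken as the resting form of the target.

**Step 1**
Reactants: 1 (+)-sclareolide
Product: 2 8-epi-sclareolide
Conditions: conc. H2SO4, HCO2H, rt
Reagents that add atoms: none
Why: Acid-catalysed lactone equilibration through alkyl–oxygen cleavage: the tertiary C8–O bond ionises and the carboxyl group recloses from the β face to the more stable cis-fused γ-lactone, which sets the 8β-oxygen/8α-methyl centre of the target while C5, C9 and C10 stay as in 1.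

**Step 2**
Reactants: 2 8-epi-sclareolide
Product: 4 11-hydroxy-8-epi-sclareolide (C11 epimers), via potassium enolate 3 (not isolated)
Conditions: KN(SiMe3)2, THF, −78 °C; 2-(phenylsulfonyl)-3-phenyloxaziridine, −78 °C; AcOH
Reagents that add atoms: 2-(phenylsulfonyl)-3-phenyloxaziridine, O=S(=O)(N1OC1c1ccccc1)c1ccccc1
Why: Davis oxidation of a lactone enolate places on C11 the oxygen that later lets C12 be cut away; the new C11 centre is destroyed in step 4, so its configuration is of no consequence.

**Step 3**
Reactants: 4 11-hydroxy-8-epi-sclareolide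
Product: 5 8-epi-homodrimane-8β,11,12-triol
Conditions: LiAlH4, THF, 0 °C → rt
Reagents that add atoms: none
Why: LiAlH4 reduction of a lactone to the diol opens the ring to the 8β,11,12-triol and touches no stereocentre.

**Step 4**
Reactants: 5 8-epi-homodrimane-8β,11,12-triol
Product: 6 8β-hydroxydriman-11-al
Conditions: NaIO4, THF/H2O, 0 °C → rt
Reagents that add atoms: none
Why: Malaprade glycol cleavage breaks only the vicinal C11–C12 diol (the C8 hydroxyl is 1,3 to C11), removes C12 as formaldehyde and, being neutral, leaves the C9 centre next to the new aldehyde intact.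

**Step 5**
Reactants: 6 8β-hydroxydriman-11-al
Product: 7 9β-ethynyl 8β-alcohol (terminal alkyne C11≡C1'H)
Conditions: dimethyl (1-diazo-2-oxopropyl)phosphonate, K2CO3, MeOH, 0 °C → rt
Reagents that add atoms: dimethyl (1-diazo-2-oxopropyl)phosphonate, CC(=O)C(=[N+]=[N-])P(=O)(OC)OC
Why: Seyferth–Gilbert homologation in the Ohira–Bestmann variant adds C1' and gives the terminal alkyne under carbonate base that is too weak to remove the shielded axial H9 quickly, so C9 should keep its configuration and the free hydroxyl, a poor leaving group, should stay.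

**Step 6**
Reactants: 7 9β-ethynyl 8β-alcohol
Product: 8 C8 trimethylsilyl ether of 7
Conditions: TMSOTf, 2,6-lutidine, CH2Cl2, −78 → 0 °C
Reagents that add atoms: trimethylsilyl triflate, C[Si](C)(C)OS(=O)(=O)C(F)(F)F
Why: Silyl ether formation with the small and highly electrophilic TMSOTf should reach the axial tertiary hydroxyl that is syn-axial to the C10 methyl; crowding makes this trimethylsilyl ether unusually robust, it keeps the oxygen away from base, rhodium and phosphonium reagents, and it needs no step of its own for removal.

**Step 7**
Reactants: 9 ethyl 4-chloroacetoacetate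
Product: 10 ethyl 4-(4-methoxybenzyloxy)-3-oxobutanoate
Conditions: 4-methoxybenzyl alcohol, NaH (2.2 equiv), THF, 0 °C → rt; AcOH
Reagents that add atoms: 4-methoxybenzyl alcohol, COc1ccc(CO)cc1
Why: Williamson ether synthesis by SN2 displacement at the α-chloro ketone, done now because the same chloride would be neopentyl-like and inert once C4' is a ketal; the second equivalent of NaH holds the β-keto ester as its enolate and so shields ketone and ester from the alkoxide.

**Step 8**
Reactants: 10 ethyl 4-(4-methoxybenzyloxy)-3-oxobutanoate
Product: 11 ethyl 2-[2-(4-methoxybenzyloxymethyl)-1,3-dioxolan-2-yl]acetate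
Conditions: HOCH2CH2OH, PPTS (cat.), toluene, reflux, Dean–Stark
Reagents that add atoms: ethylene glycol, OCCO
Why: Acid-catalysed ketalisation of a β-keto ester with azeotropic removal of water; PPTS is mild enough for the PMB ether.

**Step 9**
Reactants: 11 ketal ester
Product: 12 N-methoxy-N-methyl-2-[2-(4-methoxybenzyloxymethyl)-1,3-dioxolan-2-yl]acetamide
Conditions: MeNH(OMe)·HCl, i-PrMgCl, THF, −20 → 0 °C; aq. NH4Cl
Reagents that add atoms: N,O-dimethylhydroxylamine hydrochloride, CNOC.Cl
Why: Aminolysis of the ester with the magnesium amide of N,O-dimethylhydroxylamine (Weinreb amide synthesis) gives an acyl donor that accepts one carbanion only, and the low temperature holds back enolisation toward the β-ketal.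

**Step 10**
Reactants: 8 C8 trimethylsilyl ether alkyne; 12 Weinreb amide
Product: 14 ynone (C2' ketone; C4' dioxolane; C5' OPMB), via lithium acetylide 13 (not isolated)
Conditions: 8, n-BuLi, THF, −78 °C; then 12, −78 → −20 °C; AcOH
Reagents that add atoms: none
Why: Weinreb ketone synthesis: the weakly basic lithium acetylide adds to the amide faster than it deprotonates C3', addition stops after one equivalent, and the acidic quench frees the base-sensitive β-ketal ynone in a neutral medium, forming the C1'–C2' bond.

**Step 11**
Reactants: 14 ynone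
Product: 15 bis-dioxolane PMB ether
Conditions: (TMSOCH2)2, TMSOTf (10 mol %), CH2Cl2, −78 → −30 °C; pyridine
Reagents that add atoms: 1,2-bis(trimethylsilyloxy)ethane, C[Si](C)(C)OCCO[Si](C)(C)C
Why: Noyori ketalisation (bis-silyl glycol ether, catalytic TMSOTf), an aprotic low-temperature method that is established for conjugated ynones and gives inert (Me3Si)2O in place of water, so that conjugate addition of glycol at C11, β-elimination of the C4' ketal and loss of PMB or silyl groups should not compete.

**Step 12**
Reactants: 15 bis-dioxolane PMB ether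
Product: 16 bis-dioxolane primary alcohol (C5' CH2OH)
Conditions: DDQ, CH2Cl2/pH 7 buffer, 0 °C
Reagents that add atoms: none
Why: Oxidative PMB ether cleavage with DDQ (hydride abstraction from the electron-rich benzylic position, then hydrolysis) in buffered medium leaves alkyne, dioxolanes and the hindered silyl ether alone.

**Step 13**
Reactants: 16 bis-dioxolane primary alcohol
Product: 17 bis-dioxolane alkynal (C8 OTMS)
Conditions: Dess–Martin periodinane, pyridine, CH2Cl2, 0 °C → rt
Reagents that add atoms: none
Why: Dess–Martin oxidation under pyridine buffer stops at the aldehyde, which has a fully substituted α-carbon and so can neither enolise nor epimerise.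

**Step 14**
Reactants: 17 bis-dioxolane alkynal
Product: 18 bis-dioxolane ylidene cyclopentanol, (5'S), C9 cis to C2'
Conditions: Rh(cod)2OTf (5 mol %), Cl,MeO-BIPHEP (5 mol %, enantiomer chosen for the drawn C5' configuration), 2-naphthoic acid (5 mol %), H2 (1 atm), ClCH2CH2Cl, 45 °C
Reagents that add atoms: none
Why: The cationic bisphosphine complex of monovalent rhodium binds the alkyne and the aldehyde of 17 together and couples them oxidatively to a five-membered oxarhodacycle of trivalent rhodium (new C1'–C5' bond, Rh–C11 and Rh–O bonds); the carboxylic acid protonates the Rh–O bond, H2 is then split on the rhodium carboxylate, and C11–H reductive elimination frees 18 and the catalyst. The reaction type is the known hydrogen-mediated asymmetric reductive cyclisation of acetylenic aldehydes of the hex-5-ynal type, here applied to a bulkier alkyne. Ring C closes in the 5-exo-dig mode, and because C5' and hydrogen are delivered to the same side of the alkyne, H11 ends cis to C5' and the decalin carbon C9 cis to C2', which is the geometry of the target. The one new stereocentre, C5' (S), is fixed by the chiral bisphosphine through its choice of aldehyde face in the coupling, since C9, the nearest decalin centre, sits beyond the linear alkyne and should exert little bias. The step needs C–C coupling to be faster than simple hydrogenation of alkyne or aldehyde, and it needs one electrophile only: both ketone carbons are dioxolanes, so the alkyne is not a conjugate acceptor, the aldehyde carries no α-hydrogen, the two spiro ketals fold the three-atom tether (gem-disubstituent effect), and the silylated C8 oxygen can neither bind rhodium nor add to the alkyne.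

**Step 15**
Reactants: 18 bis-dioxolane ylidene cyclopentanol
Product: 19 (5'R)-chloride, bis-dioxolane, C8 OTMS
Conditions: PPh3, Cl3CC(O)CCl3, CH2Cl2, −20 → 0 °C
Reagents that add atoms: hexachloroacetone, O=C(C(Cl)(Cl)Cl)C(Cl)(Cl)Cl
Why: Appel-type deoxychlorination (PPh3/hexachloroacetone, a neutral variant suited to allylic alcohols): chloride displaces the oxyphosphonium group by SN2 with inversion, (5'S) to (5'R); ionisation is disfavoured by the two electron-withdrawing ketal carbons on the allyl system, SN2' attack at C11 is blocked by the decalin, and the step is placed before ketal removal because the free enolised 1,3-dione would itself be chlorinated by the reagent and the α-ketol could scramble C5'.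

**Step 16**
Reactants: 19 (5'R)-chloride
Product: 21 CNP0279879.2 (target), via 1,3-dione tautomer 20 (not isolated)
Conditions: p-TsOH·H2O, THF/H2O (3:1), rt
Reagents that add atoms: water, O
Why: Acid hydrolysis of silyl ether and ketals: the trimethylsilyl ether and the allylic C2' dioxolane go first, the C4' dioxolane, deactivated by the neighbouring chlorine, then leaves by way of the C2'-derived enol (vinylogous β-elimination and hydrolysis of the enol ether), and dione 20 enolises at once toward C3' to the conjugated vinylogous acid, which draws enolisation away from C5' and keeps the (5'R) centre, while dilute non-nucleophilic acid at room temperature should spare the tertiary C8 alcohol.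

**Compound list**
1 | (+)-sclareolide (trans-fused lactone; 8α-O, 8β-CH3, 9α-H, 5α-H, 10β-CH3) | CC1(C)CCC[C@]2(C)[C@H]3CC(=O)O[C@]3(C)CC[C@@H]12 | starting material
2 | 8-epi-sclareolide (cis-fused lactone; 8β-O, 8α-CH3) | CC1(C)CCC[C@]2(C)[C@H]3CC(=O)O[C@@]3(C)CC[C@@H]12 | intermediate
3 | potassium enolate of 2 (not isolated) | CC1(C)CCC[C@]2(C)[C@H]3C=C([O-])O[C@@]3(C)CC[C@@H]12.[K+] | intermediate
4 | 11-hydroxy-8-epi-sclareolide (C11 epimers, centre erased in step 4) | CC1(C)CCC[C@]2(C)[C@H]3C(O)C(=O)O[C@@]3(C)CC[C@@H]12 | intermediate
5 | 8-epi-homodrimane-8β,11,12-triol (C11 epimers) | CC1(C)CCC[C@]2(C)[C@@H](C(O)CO)[C@@](C)(O)CC[C@@H]12 | intermediate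
6 | 8β-hydroxydriman-11-al (9β-CHO, 9α-H) | CC1(C)CCC[C@]2(C)[C@@H](C=O)[C@@](C)(O)CC[C@@H]12 | intermediate
7 | 9β-ethynyl 8β-alcohol (C11≡C1'H) | CC1(C)CCC[C@]2(C)[C@@H](C#C)[C@@](C)(O)CC[C@@H]12 | intermediate
8 | C8 trimethylsilyl ether of 7 | CC1(C)CCC[C@]2(C)[C@@H](C#C)[C@@](C)(O[Si](C)(C)C)CC[C@@H]12 | intermediate
9 | ethyl 4-chloroacetoacetate | CCOC(=O)CC(=O)CCl | starting material
10 | ethyl 4-(4-methoxybenzyloxy)-3-oxobutanoate | CCOC(=O)CC(=O)COCc1ccc(OC)cc1 | intermediate
11 | ethyl 2-[2-(4-methoxybenzyloxymethyl)-1,3-dioxolan-2-yl]acetate | CCOC(=O)CC1(COCc2ccc(OC)cc2)OCCO1 | intermediate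
12 | N-methoxy-N-methyl-2-[2-(4-methoxybenzyloxymethyl)-1,3-dioxolan-2-yl]acetamide | CON(C)C(=O)CC1(COCc2ccc(OC)cc2)OCCO1 | intermediate
13 | lithium acetylide of 8 (not isolated) | CC1(C)CCC[C@]2(C)[C@@H](C#C[Li])[C@@](C)(O[Si](C)(C)C)CC[C@@H]12 | intermediate
14 | ynone (C2' ketone, C4' dioxolane, C5' OPMB, C8 OTMS) | CC1(C)CCC[C@]2(C)[C@@H](C#CC(=O)CC3(COCc4ccc(OC)cc4)OCCO3)[C@@](C)(O[Si](C)(C)C)CC[C@@H]12 | intermediate
15 | bis-dioxolane PMB ether | CC1(C)CCC[C@]2(C)[C@@H](C#CC3(OCCO3)CC4(COCc5ccc(OC)cc5)OCCO4)[C@@](C)(O[Si](C)(C)C)CC[C@@H]12 | intermediate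
16 | bis-dioxolane primary alcohol | CC1(C)CCC[C@]2(C)[C@@H](C#CC3(OCCO3)CC4(CO)OCCO4)[C@@](C)(O[Si](C)(C)C)CC[C@@H]12 | intermediate
17 | bis-dioxolane alkynal (key-step precursor, C8 OTMS) | CC1(C)CCC[C@]2(C)[C@@H](C#CC3(OCCO3)CC4(C=O)OCCO4)[C@@](C)(O[Si](C)(C)C)CC[C@@H]12 | intermediate
18 | bis-dioxolane ylidene cyclopentanol (key-step product; 5'S; C9 cis to C2'; C8 OTMS) | CC1(C)CCC[C@]2(C)[C@@H](/C=C3\C4(OCCO4)CC5(OCCO5)[C@H]3O)[C@@](C)(O[Si](C)(C)C)CC[C@@H]12 | intermediate
19 | (5'R)-chloride, bis-dioxolane, C8 OTMS, C9 cis to C2' | CC1(C)CCC[C@]2(C)[C@@H](/C=C3\C4(OCCO4)CC5(OCCO5)[C@@H]3Cl)[C@@](C)(O[Si](C)(C)C)CC[C@@H]12 | intermediate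
20 | 1,3-dione tautomer of the target (not isolated) | CC1(C)CCC[C@]2(C)[C@@H](/C=C3\C(=O)CC(=O)[C@@H]3Cl)[C@@](C)(O)CC[C@@H]12 | intermediate
21 | CNP0279879.2 (8β-OH, 5'R chloride, C2' enol, C4' ketone, C9 cis to C2') | CC1(C)CCC[C@]2(C)[C@@H](/C=C3\C(O)=CC(=O)[C@@H]3Cl)[C@@](C)(O)CC[C@@H]12 | target

**Step count**
Total: 16 steps. Longest linear sequence: 13 steps (steps 1–6 and 10–16). Steps 7–9 form the short branch.

**Steps most likely to fail**

Step 14.
- What may go wrong: C11 sits next to C9, which lies between two fully substituted carbons. The oxidative coupling may therefore be slow, and plain hydrogenation of the alkyne or aldehyde, decarbonylation, or poor selection of the aldehyde face may take over.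
- Fallback: it sets out from 17 and returns at 18, and it separates ring closure from the stereocentre.
- First stage: without hydrogen, a cationic rhodium bisphosphine catalyst ([Rh(cod)2]BF4, rac-BINAP, CH2Cl2, rt) should bring about intramolecular hydroacylation of the 5-alkynal. This is a syn addition of the acyl carbon and the aldehyde hydrogen across the alkyne, and it gives the ylidene cyclopentanone F1 with the same alkene geometry.
- Second stage: Corey–Bakshi–Shibata reduction (the Me-CBS oxazaborolidine enantiomer that delivers hydride to the required face, catecholborane, toluene, −78 °C) then sets (5'S) under reagent control and gives 18.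

Step 15.
- What may go wrong: displacement at a carbon flanked by a spiro ketal may be sluggish. Collapse of the ion pair with retention, or allylic transposition toward C11, may then erode the configuration.
- Fallback: it sets out from 18 and returns at 21, and it moves the displacement to the very end, where the carbon is both allylic and α to a ketone.
- First stage: MsCl and Et3N (CH2Cl2, −20 °C) give the (5'S)-mesylate F2.
- Second stage: p-TsOH·H2O in THF/H2O removes both dioxolanes and the silyl ether to give the mesyloxy vinylogous acid F3.
- Third stage: one equivalent of LiCl in acetone at 0 °C displaces the mesylate by SN2 with inversion and gives 21 directly. The chloride charge is kept near stoichiometric so that degenerate chloride exchange cannot scramble C5'.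

Step 5.
- What may go wrong: the aldehyde is wedged between two fully substituted carbons, so addition of the diazophosphonate anion may be slow. The basic methanol then has time for retro-aldol opening of ring B, loss of water to the conjugated enal, or epimerisation at C9.
- Fallback: it sets out from 6 and returns at 13, and it avoids protic base altogether.
- First stage: N-(trimethylsilyl)imidazole (CH2Cl2, rt) gives the silyloxy aldehyde F4.
- Second stage: Corey–Fuchs olefination (CBr4, PPh3, CH2Cl2, 0 °C) gives the 1,1-dibromoalkene F5.
- Third stage: n-BuLi (2.1 equiv, THF, −78 °C) converts F5 by bromine–lithium exchange and rearrangement into lithium acetylide 13. This enters step 10 in the same flask, so steps 5 and 6 are both bypassed.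

**Further compounds**
F1 | step 14 | ylidene cyclopentanone (C5' ketone, bis-dioxolane, C8 OTMS, C9 cis to C2') | CC1(C)CCC[C@]2(C)[C@@H](/C=C3\C4(OCCO4)CC5(OCCO5)C3=O)[C@@](C)(O[Si](C)(C)C)CC[C@@H]12
F2 | step 15 | (5'S)-mesylate of 18 | CC1(C)CCC[C@]2(C)[C@@H](/C=C3\C4(OCCO4)CC5(OCCO5)[C@H]3OS(C)(=O)=O)[C@@](C)(O[Si](C)(C)C)CC[C@@H]12
F3 | step 15 | (5'S)-mesyloxy vinylogous acid (8β-OH free, C2' enol, C4' ketone) | CC1(C)CCC[C@]2(C)[C@@H](/C=C3\C(O)=CC(=O)[C@H]3OS(C)(=O)=O)[C@@](C)(O)CC[C@@H]12
F4 | step 5 | 8β-(trimethylsilyloxy)driman-11-al | CC1(C)CCC[C@]2(C)[C@@H](C=O)[C@@](C)(O[Si](C)(C)C)CC[C@@H]12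
F5 | step 5 | 1,1-dibromoalkene from F4 | CC1(C)CCC[C@]2(C)[C@@H](C=C(Br)Br)[C@@](C)(O[Si](C)(C)C)CC[C@@H]12
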